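**Retrosynthetic overview**

1. The target is (5S,9R,10S,13S)-15-acetoxylabd-7-en-17-oic acid (labdane numbering: rings A and B are C1–C10, the side chain is C11–C16, the carboxyl is C17). C17 is cut first: hydroxycarbonylation of the Δ7 enol triflate of a C8 ketone; the acetate comes from a silyl ether.
2. Ring A is then removed by cutting C2–C3 and C4–C5 together: a radical [4+2] annulation in which isobutene supplies C3, C4 and both C4 methyl groups.
3. Enabling feature: in ring B, C5 is a bare CH between the two quaternary carbons C4 and C10. It can therefore be carried as a ketone-level carbon (N-aziridinylimine) that accepts the C4 radical, loses N2 and takes its hydrogen last, while the two-carbon arm C1–C2 on C10 (a bromide) starts the chain.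
4. Ring B is bought as p-benzoquinone mono(dimethyl ketal): one copper-catalysed asymmetric conjugate addition sets C9, two enolate alkylations relay it to C10, and the ketal is the latent C8 carbonyl.
5. The side chain with C13 is (S)-citronellol minus acetone and CO2 (C11–C15 and C16 are citronellol C5–C1 and its methyl). Ring order: ring B is present from the start, ring A is closed in the key step.

Key step: step 9

Remark: 1-amino-2-phenylaziridine is used as the racemate (its stereocentre leaves as styrene), so compound 13 is drawn without configuration at that carbon. TBS = tert-butyldimethylsilyl.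

**Route**

Step 1
Reactants: 1 (S)-citronellol
Product: 2 (S)-tert-butyl[(3,7-dimethyloct-6-en-1-yl)oxy]dimethylsilane
Conditions: TBSCl, imidazole, DMF, rt
Reagents that add atoms: tert-butyldimethylsilyl chloride, CC(C)(C)[Si](C)(C)Cl
Why: Standard silylation of the primary alcohol protects the future C15 oxygen against the enolate chemistry to come, and C13 is bought with the starting material.

Step 2
Reactants: 2 TBS ether of (S)-citronellol
Product: 3 (S)-6-(TBSO)-4-methylhexanoic acid
Conditions: RuCl3·xH2O (2 mol%), NaIO4, NaHCO3, MeCN/EtOAc/H2O, rt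
Reagents that add atoms: sodium periodate, [Na+].[O-][I](=O)(=O)=O; water, O
Why: RuO4-type oxidative cleavage of the trisubstituted alkene excises the isopropylidene carbon as acetone and leaves the carboxylic acid without touching the stereocentre.

Step 3
Reactants: 3 (S)-6-(TBSO)-4-methylhexanoic acid
Product: 4 (R)-tert-butyldimethyl[(3-methylpent-4-en-1-yl)oxy]silane
Conditions: Pb(OAc)4, Cu(OAc)2 (cat.), pyridine, PhH, 80 °C
Reagents that add atoms: none
Why: Oxidative decarboxylation (Kochi reaction) generates the primary alkyl radical, which Cu(OAc)2 oxidises to the terminal alkene, so the chain now ends at the future C11.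

Step 4
Reactants: 4 (R)-TBSO-3-methylpent-4-ene; 5 4,4-dimethoxycyclohexa-2,5-dien-1-one
Product: 7 (R)-5-[(S)-5-(TBSO)-3-methylpentyl]-4,4-dimethoxycyclohex-2-en-1-one, via alkylzirconocene chloride 6 (not isolated)
Conditions: Cp2Zr(H)Cl, CH2Cl2, rt; then 5, (CuOTf)2·C6H6 (5 mol%), BINOL-derived phosphoramidite ligand (10 mol%, enantiomer giving R at the new centre), Et2O, rt; aq. NH4Cl
Reagents that add atoms: none
Why: Hydrozirconation places the metal on the terminal carbon, and copper-catalysed asymmetric conjugate addition transfers the alkyl group to a β-carbon of the symmetrical dienone, the chiral copper–phosphoramidite complex choosing the enone face and so setting C9.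

Step 5
Reactants: 7 (R)-5-[(S)-5-(TBSO)-3-methylpentyl]-4,4-dimethoxycyclohex-2-en-1-one
Product: 9 (5R,6R)-5-[(S)-5-(TBSO)-3-methylpentyl]-4,4-dimethoxy-6-methylcyclohex-2-en-1-one (methyl trans to the side chain), via lithium enolate 8 (not isolated)
Conditions: LDA, THF, −78 °C; MeI, −78 to −20 °C
Reagents that add atoms: iodomethane, CI
Why: Enolate alkylation at the only enolisable α-carbon (the other α-carbon is vinylic) should occur anti to the neighbouring side chain; this centre is planarised again in step 6, so its configuration is of no consequence.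

Step 6
Reactants: 9 (5R,6R)-6-methyl enone
Product: 11 (5R,6R)-6-(2-bromoethyl)-5-[(S)-5-(TBSO)-3-methylpentyl]-4,4-dimethoxy-6-methylcyclohex-2-en-1-one (methyl cis to the side chain), via lithium enolate 10 (not isolated)
Conditions: LDA, THF, −78 °C; BrCH2CH2OTf, −78 to 0 °C
Reagents that add atoms: 2-bromoethyl trifluoromethanesulfonate, O=S(=O)(OCCBr)C(F)(F)F
Why: Second enolate alkylation at the same carbon, in which the triflate end of the reagent reacts and the electrophile enters anti to the vicinal side chain (held pseudo-axial by allylic 1,2-strain with the enolate methyl), so that the quaternary C10 should form with methyl cis to the side chain.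

Step 7
Reactants: 11 (5R,6R)-6-(2-bromoethyl) enone
Product: 12 (2R,3R)-2-(2-bromoethyl)-3-[(S)-5-(TBSO)-3-methylpentyl]-4,4-dimethoxy-2-methylcyclohexan-1-one
Conditions: H2 (1 atm), Pd/C, EtOAc, rt
Reagents that add atoms: none
Why: Heterogeneous hydrogenation saturates the conjugated C6=C7 bond and frees the ketone from conjugation, while the primary bromide, ketal and silyl ether should survive under neutral conditions.

Step 8
Reactants: 12 (2R,3R)-2-(2-bromoethyl) ketone
Product: 13 (E)-N-{(2R,3R)-2-(2-bromoethyl)-3-[(S)-5-(TBSO)-3-methylpentyl]-4,4-dimethoxy-2-methylcyclohexylidene}-2-phenylaziridin-1-amine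
Conditions: 1-amino-2-phenylaziridine (racemic), AcOH (cat.), MeOH, 0 °C to rt
Reagents that add atoms: 1-amino-2-phenylaziridine, NN1CC1c1ccccc1
Why: Condensation gives the N-aziridinylimine (N–N bond turned away from the quaternary α-carbon), which turns C5 into a radical acceptor that can afterwards shed its nitrogen completely.

Step 9
Reactants: 13 N-aziridinylimine; 14 isobutene
Product: 15 tert-butyl{[(S)-5-[(1R,4aS,8aS)-2,2-dimethoxy-5,5,8a-trimethyldecahydronaphthalen-1-yl]-3-methylpentyl]oxy}dimethylsilane
Conditions: 14 (liquefied, co-solvent, about 1:1 with PhH), Bu3SnH (syringe pump), AIBN, sealed vessel, 80 °C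
Reagents that add atoms: none
Why: Proposed new method: the tributyltin radical abstracts bromine from C2, the primary radical adds to the CH2 terminus of isobutene (C2–C3), and the tertiary radical so formed at C4 closes ring A by 6-exo-trig attack on the C=N carbon C5 (C4–C5); the aminyl radical then opens the aziridine and expels styrene and N2, leaving a ring-fusion radical at C5 that takes hydrogen from Bu3SnH. The closest known reactions are tin hydride-mediated radical cyclisations onto N-aziridinylimines (the carbonyl carbon serves first as radical acceptor, then as radical donor) and alkyl halide/alkene radical annulations; what is new is the capture of an unactivated alkene before that ring closure. C5 is the only new stereocentre and is set in the last event: the stannane should approach the planar C5 radical from the α-face, away from the axial methyl groups on C10 and C4, to give the chair–chair trans-decalin with 5α-H. The step needs the primary radical to meet isobutene before it is reduced; this is secured by isobutene as co-solvent, slow addition of the stannane, and the lack of any favourable ring closure of the primary radical itself (only a four-membered ring onto C5 is possible). The nucleophilic tertiary adduct radical is polarity-matched to the C=N acceptor and should cyclise faster than it is reduced or adds a second isobutene.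

Step 10
Reactants: 15 trans-decalin dimethyl ketal
Product: 16 (1R,4aS,8aS)-1-[(S)-5-(TBSO)-3-methylpentyl]-5,5,8a-trimethyloctahydronaphthalen-2(1H)-one
Conditions: PPTS (cat.), acetone/H2O, rt
Reagents that add atoms: water, O
Why: Mild acid-catalysed ketal hydrolysis unveils the C8 ketone while the primary silyl ether should survive, and C9 (now α to the ketone) already carries its side chain in the thermodynamically preferred equatorial position.

Step 11
Reactants: 16 C8 ketone
Product: 18 (1R,4aS,8aS)-1-[(S)-5-(TBSO)-3-methylpentyl]-5,5,8a-trimethyl-1,4,4a,5,6,7,8,8a-octahydronaphthalen-2-yl trifluoromethanesulfonate, via potassium enolate 17 (not isolated)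
Conditions: KHMDS, THF, −78 °C; PhNTf2, −78 °C to rt
Reagents that add atoms: N-phenylbis(trifluoromethanesulfonimide), O=S(=O)(N(c1ccccc1)S(=O)(=O)C(F)(F)F)C(F)(F)F
Why: Kinetic deprotonation by the bulky amide should take a proton from the C7 methylene and not from the C9 methine next to the quaternary C10, and O-sulfonylation of the enolate then gives the Δ7 enol triflate regioselectively.

Step 12
Reactants: 18 enol triflate silyl ether
Product: 19 (1R,4aS,8aS)-1-[(S)-5-acetoxy-3-methylpentyl]-5,5,8a-trimethyl-1,4,4a,5,6,7,8,8a-octahydronaphthalen-2-yl trifluoromethanesulfonate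
Conditions: Ac2O, FeCl3 (cat.), CH2Cl2, 0 °C
Reagents that add atoms: acetic anhydride, CC(=O)OC(C)=O
Why: Lewis acid-catalysed acetolysis converts the silyl ether directly into the acetate while the vinyl triflate is inert, so that no strongly basic step follows the introduction of the acetate.

Step 13
Reactants: 19 enol triflate acetate
Product: 20 (1R,4aS,8aS)-1-[(S)-5-acetoxy-3-methylpentyl]-5,5,8a-trimethyl-1,4,4a,5,6,7,8,8a-octahydronaphthalene-2-carboxylic acid (the target)
Conditions: Pd(OAc)2 (cat.), dppf, CO (1 atm), H2O, Et3N, DMF, 60 °C; then aq. citric acid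
Reagents that add atoms: carbon monoxide, [C-]#[O+]; water, O
Why: Palladium-catalysed hydroxycarbonylation of the vinyl triflate (oxidative addition, CO insertion, capture of the acylpalladium by water) installs C17 as the free acid on C8 with the C7=C8 bond already in place, and the acetate should be stable to Et3N/water at this temperature.

**Compound list**

1 | (S)-citronellol, (S)-3,7-dimethyloct-6-en-1-ol | OCC[C@@H](C)CCC=C(C)C | starting material
2 | (S)-tert-butyl[(3,7-dimethyloct-6-en-1-yl)oxy]dimethylsilane | CC(C)(C)[Si](C)(C)OCC[C@@H](C)CCC=C(C)C | intermediate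
3 | (S)-6-(TBSO)-4-methylhexanoic acid | CC(C)(C)[Si](C)(C)OCC[C@@H](C)CCC(=O)O | intermediate
4 | (R)-tert-butyldimethyl[(3-methylpent-4-en-1-yl)oxy]silane | CC(C)(C)[Si](C)(C)OCC[C@@H](C)C=C | intermediate
5 | 4,4-dimethoxycyclohexa-2,5-dien-1-one (p-benzoquinone mono(dimethyl ketal)) | COC1(OC)C=CC(=O)C=C1 | starting material
6 | chloro[(R)-5-(TBSO)-3-methylpentyl]bis(cyclopentadienyl)zirconium | CC(C)(C)[Si](C)(C)OCC[C@@H](C)CC[Zr](Cl)(C1C=CC=C1)C1C=CC=C1 | intermediate (not isolated)
7 | (R)-5-[(S)-5-(TBSO)-3-methylpentyl]-4,4-dimethoxycyclohex-2-en-1-one | CC(C)(C)[Si](C)(C)OCC[C@@H](C)CC[C@H]1C(OC)(OC)C=CC(=O)C1 | intermediate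
8 | lithium dienolate of 7 (O–Li on the former carbonyl carbon, C=C to the former α-CH2) | CC(C)(C)[Si](C)(C)OCC[C@@H](C)CC[C@H]1C(OC)(OC)C=CC(O[Li])=C1 | intermediate (not isolated)
9 | (5R,6R)-5-[(S)-5-(TBSO)-3-methylpentyl]-4,4-dimethoxy-6-methylcyclohex-2-en-1-one | CC(C)(C)[Si](C)(C)OCC[C@@H](C)CC[C@H]1C(OC)(OC)C=CC(=O)[C@@H]1C | intermediate
10 | lithium dienolate of 9 | CC(C)(C)[Si](C)(C)OCC[C@@H](C)CC[C@H]1C(OC)(OC)C=CC(O[Li])=C1C | intermediate (not isolated)
11 | (5R,6R)-6-(2-bromoethyl)-5-[(S)-5-(TBSO)-3-methylpentyl]-4,4-dimethoxy-6-methylcyclohex-2-en-1-one | CC(C)(C)[Si](C)(C)OCC[C@@H](C)CC[C@H]1C(OC)(OC)C=CC(=O)[C@]1(C)CCBr | intermediate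
12 | (2R,3R)-2-(2-bromoethyl)-3-[(S)-5-(TBSO)-3-methylpentyl]-4,4-dimethoxy-2-methylcyclohexan-1-one | CC(C)(C)[Si](C)(C)OCC[C@@H](C)CC[C@H]1C(OC)(OC)CCC(=O)[C@]1(C)CCBr | intermediate
13 | (E)-N-aziridinylimine of 12 with 1-amino-2-phenylaziridine | CC(C)(C)[Si](C)(C)OCC[C@@H](C)CC[C@H]1C(OC)(OC)CC/C(=N\N2CC2c2ccccc2)[C@]1(C)CCBr | intermediate
14 | isobutene (2-methylpropene) | CC(C)=C | starting material
15 | tert-butyl{[(S)-5-[(1R,4aS,8aS)-2,2-dimethoxy-5,5,8a-trimethyldecahydronaphthalen-1-yl]-3-methylpentyl]oxy}dimethylsilane | CC(C)(C)[Si](C)(C)OCC[C@@H](C)CC[C@H]1C(OC)(OC)CC[C@H]2C(C)(C)CCC[C@]12C | intermediate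
16 | (1R,4aS,8aS)-1-[(S)-5-(TBSO)-3-methylpentyl]-5,5,8a-trimethyloctahydronaphthalen-2(1H)-one | CC(C)(C)[Si](C)(C)OCC[C@@H](C)CC[C@H]1C(=O)CC[C@H]2C(C)(C)CCC[C@]12C | intermediate
17 | potassium Δ7-enolate of 16 | CC(C)(C)[Si](C)(C)OCC[C@@H](C)CC[C@H]1C(O[K])=CC[C@H]2C(C)(C)CCC[C@]12C | intermediate (not isolated)
18 | (1R,4aS,8aS)-1-[(S)-5-(TBSO)-3-methylpentyl]-5,5,8a-trimethyl-1,4,4a,5,6,7,8,8a-octahydronaphthalen-2-yl trifluoromethanesulfonate | CC(C)(C)[Si](C)(C)OCC[C@@H](C)CC[C@H]1C(OS(=O)(=O)C(F)(F)F)=CC[C@H]2C(C)(C)CCC[C@]12C | intermediate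
19 | (1R,4aS,8aS)-1-[(S)-5-acetoxy-3-methylpentyl]-5,5,8a-trimethyl-1,4,4a,5,6,7,8,8a-octahydronaphthalen-2-yl trifluoromethanesulfonate | CC(=O)OCC[C@@H](C)CC[C@H]1C(OS(=O)(=O)C(F)(F)F)=CC[C@H]2C(C)(C)CCC[C@]12C | intermediate
20 | (1R,4aS,8aS)-1-[(S)-5-acetoxy-3-methylpentyl]-5,5,8a-trimethyl-1,4,4a,5,6,7,8,8a-octahydronaphthalene-2-carboxylic acid | CC(=O)OCC[C@@H](C)CC[C@H]1C(C(=O)O)=CC[C@H]2C(C)(C)CCC[C@]12C | target

**Step count and risks**

Total step count: 13. Longest linear sequence: 13 steps (1 to 20); compounds 5 and 14 are bought.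

Steps most likely to fail:

Step 9 (Proposed new method). The primary radical may be reduced before it adds to isobutene, either directly by the stannane or after a 1,5-hydrogen shift from C6. Closure of the tertiary radical onto the hindered C=N carbon may also be slow, which would lead to telomerisation or reduction. The fallback uses known chemistry and separates the two bond formations. It sets out from 12: radical allylation with tributyl(2-methylallyl)stannane and AIBN should give the 4-methylpent-4-enyl ketone F1. Condensation with p-toluenesulfonyl hydrazide should give the tosylhydrazone F2. Hydrogen-atom-transfer initiated cyclisation (Fe(acac)3, PhSiH3, EtOH, 60 °C) should generate the same tertiary C4 radical from the 1,1-disubstituted alkene and close ring A on the hydrazone carbon, giving the cyclised N-alkyl-N′-tosylhydrazide F3. Warming with NaOAc in aqueous ethanol (loss of sulfinate, then of N2 from the diazene, as in the last stage of a Caglioti reduction) should give 15, where the route is rejoined.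

Step 8. Condensation at the ketone next to the quaternary carbon may be slow, and the primary bromide may N-alkylate the aminoaziridine or the hydrazone nitrogen. The fallback needs no C=N acceptor. It sets out from 9: its enolate 10 is quenched with allyl iodide to give the allyl enone F4. Conjugate reduction with [(Ph3P)CuH]6 should give the saturated allyl ketone F5. Prenylmagnesium chloride should add through its tertiary carbon to give the tertiary alcohol F6. Ring-closing metathesis with the second-generation Grubbs catalyst should give the bicyclic alcohol F7 (C2=C3). Dehydration with SOCl2/pyridine (only C6 offers a β-hydrogen) should give the diene F8. Hydrogenation over PtO2 from the face opposite the C10 methyl should give 15.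

Step 6. The hindered enolate may be O-alkylated by the alkyl triflate, or the triflate may undergo elimination. The fallback uses a soft allylic electrophile followed by oxidative truncation. It sets out from 9: enolate 10 is quenched with cinnamyl bromide to give the cinnamyl enone F9. Ozonolysis of the electron-rich styrenyl double bond (one equivalent of O3, −78 °C, then Me2S) should give the aldehyde F10. NaBH(OAc)3 should reduce only the aldehyde to the primary alcohol F11. CBr4/PPh3 should then give 11.

Further compounds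
F1 | step 9 | (2R,3R)-3-[(S)-5-(TBSO)-3-methylpentyl]-4,4-dimethoxy-2-methyl-2-(4-methylpent-4-en-1-yl)cyclohexan-1-one | CC(C)(C)[Si](C)(C)OCC[C@@H](C)CC[C@H]1C(OC)(OC)CCC(=O)[C@]1(C)CCCC(C)=C
F2 | step 9 | (E)-tosylhydrazone of F1 | CC(C)(C)[Si](C)(C)OCC[C@@H](C)CC[C@H]1C(OC)(OC)CC/C(=N\NS(=O)(=O)c2ccc(C)cc2)[C@]1(C)CCCC(C)=C
F3 | step 9 | N′-tosylhydrazide of the cyclised decalin, hydrazine nitrogen on the ring-fusion carbon (drawn cis to the angular methyl; this centre is lost on N2 extrusion) | CC(C)(C)[Si](C)(C)OCC[C@@H](C)CC[C@H]1C(OC)(OC)CC[C@]2(NNS(=O)(=O)c3ccc(C)cc3)C(C)(C)CCC[C@]12C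
F4 | step 8 | (5R,6R)-6-allyl-5-[(S)-5-(TBSO)-3-methylpentyl]-4,4-dimethoxy-6-methylcyclohex-2-en-1-one | CC(C)(C)[Si](C)(C)OCC[C@@H](C)CC[C@H]1C(OC)(OC)C=CC(=O)[C@]1(C)CC=C
F5 | step 8 | (2R,3R)-2-allyl-3-[(S)-5-(TBSO)-3-methylpentyl]-4,4-dimethoxy-2-methylcyclohexan-1-one | CC(C)(C)[Si](C)(C)OCC[C@@H](C)CC[C@H]1C(OC)(OC)CCC(=O)[C@]1(C)CC=C
F6 | step 8 | (2R,3R)-2-allyl-3-[(S)-5-(TBSO)-3-methylpentyl]-4,4-dimethoxy-2-methyl-1-(2-methylbut-3-en-2-yl)cyclohexan-1-ol (hydroxyl drawn trans to the C2 methyl; this centre is lost on dehydration) | CC(C)(C)[Si](C)(C)OCC[C@@H](C)CC[C@H]1C(OC)(OC)CC[C@@](O)(C(C)(C)C=C)[C@]1(C)CC=C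
F7 | step 8 | 1-[(S)-5-(TBSO)-3-methylpentyl]-2,2-dimethoxy-5,5,8a-trimethyl-1,3,4,5,8,8a-hexahydronaphthalen-4a(2H)-ol (ring-closing metathesis product) | CC(C)(C)[Si](C)(C)OCC[C@@H](C)CC[C@H]1C(OC)(OC)CC[C@@]2(O)C(C)(C)C=CC[C@]12C
F8 | step 8 | (1R,8aR)-1-[(S)-5-(TBSO)-3-methylpentyl]-2,2-dimethoxy-5,5,8a-trimethyl-1,2,3,5,8,8a-hexahydronaphthalene (diene) | CC(C)(C)[Si](C)(C)OCC[C@@H](C)CC[C@H]1C(OC)(OC)CC=C2C(C)(C)C=CC[C@]12C
F9 | step 6 | (5R,6R)-6-[(E)-cinnamyl]-5-[(S)-5-(TBSO)-3-methylpentyl]-4,4-dimethoxy-6-methylcyclohex-2-en-1-one | CC(C)(C)[Si](C)(C)OCC[C@@H](C)CC[C@H]1C(OC)(OC)C=CC(=O)[C@]1(C)C/C=C/c1ccccc1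
F10 | step 6 | aldehyde analogue of 11 (CH2CHO in place of CH2CH2Br) | CC(C)(C)[Si](C)(C)OCC[C@@H](C)CC[C@H]1C(OC)(OC)C=CC(=O)[C@]1(C)CC=O
F11 | step 6 | alcohol analogue of 11 (CH2CH2OH in place of CH2CH2Br) | CC(C)(C)[Si](C)(C)OCC[C@@H](C)CC[C@H]1C(OC)(OC)C=CC(=O)[C@]1(C)CCO
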